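**Remarks on the chemistry**

- Assumption: (S)-paraconic acid is bought as the single enantiomer; the racemic acid resolved as a salt with a chiral amine would serve equally.
- Ring atoms are labelled as in the target throughout the discussion: O1, C2 (3,4-dimethoxyphenyl), C3 (CH2OH), C4 (aroyl), C5. Compound names keep their own nomenclature numbering.
- Structure check: the S centre of 1, the trans hydroxymethylation, the 3R centre of 7, the 3aR,4R,6aR bicycle 10 and the 2R,3R,4S target form one consistent stereochemical thread, so no drawn structure needs correction. What is tightened is the handling of the precursor: its hydroxyl is unmasked under neutral conditions, and its ketone α-carbon is equilibrated by the Lewis acid before the hydride source is added.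

## Structural features

The target is a monocyclic tetrahydrofuran (O1, C2, C3, C4, C5) with a 3,4-dimethoxyphenyl group on C2, a hydroxymethyl group on C3, a 3,4,5-trimethoxybenzoyl group on C4 and an unsubstituted methylene at C5. C2, C3 and C4 are contiguous stereocentres of configuration 2R,3R,4S in this numbering, the aryl and hydroxymethyl groups being cis and the hydroxymethyl and aroyl groups trans. Three features are fragile: C4–H is alpha to the aryl ketone and epimerises, fortunately towards the trans arrangement of the target; the same ketone is beta to O1, so a strong base can expel O1 from C5; and O1–C2 is a benzylic ether of an electron-rich arene, which ionises under acid and would then relax the crowded 2,3-cis relation to trans. The real difficulty is therefore the contra-thermodynamic cis relation between C2 and C3, to be set in an absolute sense at a centre that ionises easily, while the one-carbon branches on C3 and C4 stay at different oxidation levels (alcohol and ketone). The key step exploits two latent relationships: the O1–C2 ether is the reduction product of a ketone at C2 and a hydroxyl on C5, and the hydroxymethyl carbon on C3 can be tied to a carboxyl carbon on C4 as a cis-fused gamma-lactone. In the resulting bicycle the ring fusion decides which face of C2 is open, so the cis relation comes from the shape of two fused five-membered rings and not from the weak bias of one. The lactone carbonyl carbon is the later ketone carbon, so one ring masks the alcohol, carries the acyl group and enforces the shape.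

## Logic of the disconnections

**15 to 14.** No skeletal bond is cut; only the C4–H bond is broken and re-formed. The cut is placed here because 3,4-trans is the resting state alpha to the ketone, so the last stereocentre need not be controlled kinetically. The gain is that the precursor may carry the C3 and C4 branches cis, which is exactly what a fused lactone delivers. The forward step must enolise C4 without expelling O1 from C5, and it relies on 14 and its closed form 13 being less stable than 15.

**14 to 10 and 11.** The bond between the ketone carbon and the trimethoxyphenyl ring is cut, and the primary oxygen of the C3 branch is rejoined to that carbon as a lactone. The reason is that in 10 the future ketone carbon is at the acid level and the alcohol is masked without a protecting group. The gain is the removal of one aromatic half and of all protecting-group steps. The forward step demands that 12, made from 11, adds once only to the lactone carbonyl of 10.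

**10 to 7 (key).** The O1–C2 bond and the C2–H bond are cut, which opens the tetrahydrofuran to an aryl ketone at C2 and a free hydroxyl on C5. The reason is that C3, now alpha to a ketone, no longer has to be made with a defined configuration: both epimers of 7 converge. The gain is two stereocentres (C2 and C3) and one ring. The forward step must close only through the cis-fused hemiketal 8 and deliver hydride to one face of 9.

**7 to 3 and 4.** The bond between the C2 carbonyl carbon and the dimethoxyphenyl ring is cut. The reason is that 4 is acylated cleanly para to a methoxy group and that the acid carbon of 3 is already in place. The gain is a purchased arene and a six-carbon chiral acid. The forward step must run under acid with the hydroxyl masked in the flask, because 7 is a β-acyloxy ketone that base would destroy.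

**3 to 1.** The bond between the lactone α-carbon (the future C4) and its hydroxymethyl carbon (the future C5) is cut. The reason is a stereochemical relay: the single centre of 1 directs the new centre trans, and only the new centre has to survive the next steps. The gain is a chiral-pool start of five carbons. The forward step demands high trans selectivity, since the cis adduct ends in the enantiomeric series, and it must never open the lactone of 3, whose ring-opened diacid diol is meso.

## Other disconnections considered

**Alternative 1:** The cut goes through O1–C2 and C4–C5. C5 and O1 would come from formaldehyde and C2–C3–C4 from the donor–acceptor cyclopropane A1 (aryl and silyloxymethyl trans, the malonate carbon as C4). Forward, Sn(OTf)2 would activate the diester, the carbonyl oxygen would open the ring at the benzylic carbon with inversion, and the malonate would close on the oxocarbenium carbon to give the 2,3-cis diester A2.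

- In its favour: two ring bonds and the ring are made in one convergent, catalytic step, and the cis relation follows stereospecifically from an easily drawn trans cyclopropane. In skeletal bonds made by the key step it is better than the chosen plan (two against one). In setting C2/C3 by a stereospecific substitution it is in principle its equal.
- Against it here:
  - (a) The 3,4-dimethoxyphenyl group is so strong a donor that ring opening may drift from invertive substitution towards a free benzylic cation, which would cost the cis relation.
  - (b) Formaldehyde has to be supplied as the monomer and tends to oligomerise on the Lewis acid.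
  - (c) A2 carries two esters on C4. One must be excised (LiCl, wet DMSO, heat), the other turned into the aryl ketone, C4 equilibrated and the silyl ether removed: four to five steps after the ring is made.
  - (d) A1 needs an enantioselective synthesis, for which malonate-type carbenes (for example with chiral catalysts derived from Rh2(OAc)4) are poor partners.
- Comparison: structurally the alternative builds more in one step but leaves C4 over-functionalised, whereas 10 already holds the C4 branch at the acid level that becomes the ketone. Mechanistically both plans place positive charge next to the dimethoxyphenyl ring. In the alternative that charge endangers stereochemical information that already exists; in the chosen plan it is where the information is created, under control of the bicycle. In step count the alternative would need about ten steps against five.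

**Alternative 2:** The cut is C4–C5, with C5 taken from the acetal carbon of a methoxymethyl ether on the C2 oxygen. O1–C2, both aryl groups and the ketone are already present in the open-chain enol silane A3. Forward, TMSOTf would ionise the acetal and the enol silane carbon would add to the O-alkylated formaldehyde cation (a Mukaiyama-type addition, 5-endo with respect to the cation) to give keto ester A4.

- In its favour: there is no late organometallic step and the aroyl group arrives at its final oxidation level, which is better than the chosen plan on this point. C2/C3 would come from an acyclic aldol for which dependable asymmetric versions exist. C4 settles trans by the same thermodynamic argument as in the chosen plan (equal).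
- Against it here:
  - (a) C3 bears an ester where the target has CH2OH. Its reduction next to an aryl ketone would require over-reduction (LiAlH4) and selective benzylic re-oxidation (MnO2), or a ketone protecting group: two to three extra steps.
  - (b) In A3 and A4, C3–H is alpha to the ester, so the contra-thermodynamic cis relation to the aryl group can be lost by enolisation. The base needed to make the enol silane can also expel the β-alkoxy group to a cinnamate.
  - (c) TMSOTf may ionise the electron-rich benzylic C2–O bond in competition with the acetal.
  - (d) The 5-endo closure is geometrically less favourable than the 5-exo closure of the chosen plan.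
- Comparison: structurally the alternative forms a ring C–C bond but creates no stereocentre that is not already thermodynamically determined. Mechanistically both use oxocarbenium ions; the alternative's is an unstabilised formaldehyde-derived ion in an open transition state, the chosen plan's a cyclic aryl-stabilised ion with one open face. In step count it would need about nine to ten steps (auxiliary-controlled aldol, protection, ketone and enol silane formation, cyclisation, redox adjustment) against five.

**Alternative 3:** The cut is C2–C3. The tetrahydrofuran would arise by ring contraction of the seven-membered vinyl acetal A5, whose acetal carbon becomes C2, whose enol ether β-carbon becomes C3 and whose single stereocentre becomes C4. Forward, BF3·OEt2 at low temperature would cleave the acetal C–O bond on the enol ether side, and the tethered enolate would recombine through carbon with the aryl-stabilised oxocarbenium ion (a Petasis–Ferrier-type 1,3-shift from oxygen to carbon) to give the cis aldehyde A6.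

- In its favour: a ring C–C bond and two stereocentres would be created in one step under kinetic control that is expected to favour 2,3-cis at low temperature. A5 can be assembled quickly from the 3,4-dimethoxybenzaldehyde acetal of cis-but-2-ene-1,4-diol by an enantioselective Heck-type vinylation, which also moves the double bond into the enol ether position. The step count, about five to six, is the equal of the chosen plan, and in skeletal bond construction the alternative is better.
- Against it here:
  - (a) The only stereocentre of A5 must come from an enantioselective catalytic step (Pd(OAc)2 with a chiral bisphosphine) whose selectivity with an α-arylvinyl partner would have to be established, whereas the chosen plan draws on the chiral pool.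
  - (b) A6 is an aldehyde with an epimerisable C3–H, and the electron-rich aryl group makes the C2–C3 bond formation reversible, so drift to the 2,3-trans series threatens until the aldehyde is reduced.
  - (c) The 1-arylvinyl group must be cleaved oxidatively to the ketone (OsO4/NaIO4) next to two electron-rich arenes.
  - (d) Induction from C4 to C3 operates in a flexible ion pair.
- Comparison: both plans place positive charge at C2 and rely on kinetic control for the cis relation. In the alternative the selectivity depends on an open transition state and a carbon nucleophile. In the chosen plan it depends on the convex face of a rigid bicycle and a hydride, which is why the chosen plan is judged more predictable although no shorter.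

Key step: step 3

## Route

**Step 1**
Reactants: 1 (S)-paraconic acid [(3S)-5-oxotetrahydrofuran-3-carboxylic acid]
Product: 3 (3S,4R)-4-(hydroxymethyl)-5-oxotetrahydrofuran-3-carboxylic acid (hydroxymethyl trans to carboxyl), via dilithium enolate carboxylate 2 (not isolated)
Conditions: LiN(SiMe3)2 (2.2 equiv), THF, −78 °C; CH2O (gas, from cracked paraformaldehyde), −78 → −40 °C; HCl/Et2O, −78 °C; cold aqueous work-up at pH 2
Reagents that add atoms: formaldehyde, C=O
Why: Aldol addition of a lactone enolate to monomeric formaldehyde; the carboxylate keeps the base away from the adjacent C–H (whose removal would open the ring by β-elimination) and shields one face, so the electrophile should enter trans to it and set the new centre as R. The cold anhydrous acid quench avoids hydroxide, because hydrolysis of the lactone of 3 would give a meso diacid diol and erase the configuration; any cis adduct should close to a neutral dilactone and be removed by a brief cold bicarbonate partition.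

**Step 2**
Reactants: 3 (3S,4R)-4-(hydroxymethyl)-5-oxotetrahydrofuran-3-carboxylic acid; 4 veratrole (1,2-dimethoxybenzene)
Product: 7 (3R)-4-(3,4-dimethoxybenzoyl)-3-(hydroxymethyl)dihydrofuran-2(3H)-one as the mixture of C4 epimers, via mixed anhydride 5 (not isolated), via keto trifluoroacetate 6 (not isolated)
Conditions: (CF3CO)2O (5 equiv; 3 added to it first), 85% H3PO4 (1 equiv), 4 (1.5 equiv), MeCN, 0 °C → rt; then MeOH, NaHCO3 (cat.), 0 °C
Reagents that add atoms: none
Why: Friedel–Crafts acylation of an activated arene by a carboxylic acid through its mixed trifluoroacetic anhydride, with the hydroxyl masked in the same flask as its trifluoroacetate and veratrole reacting para to a methoxy group. Neutral methanolysis then frees the alcohol without the base that would eliminate this β-acyloxy ketone; lactone C3 (R) is untouched, while lactone C4 becomes labile, which is intended, and any cis epimer is expected to rest as hemiketal 8.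

**Step 3**
Reactants: 7 (3R)-4-(3,4-dimethoxybenzoyl)-3-(hydroxymethyl)dihydrofuran-2(3H)-one (both C4 epimers)
Product: 10 (3aR,4R,6aR)-4-(3,4-dimethoxyphenyl)tetrahydro-1H,3H-furo[3,4-c]furan-1-one (cis-fused; aryl on the concave face), via bicyclic hemiketal 8 (not isolated), via oxocarbenium ion 9 (not isolated)
Conditions: BF3·OEt2 (2.5 equiv), CH2Cl2, 0 °C (equilibration); then Et3SiH (4 equiv), −78 → −30 °C; Et3N, then aq. NaHCO3 at −30 °C
Reagents that add atoms: none
Why: BF3 enolises the aryl ketone, so the ketone α-carbon of 7 (C3 in target numbering) equilibrates, and only the epimer with C3 and C4 cis can add the C5 hydroxyl to the ketone; this 5-exo-trig closure gives the cis-fused hemiketal 8, so the configuration of C3 is selected by the strain that forbids a trans-fused pair of five-membered rings. Ionisation of 8 gives the aryl-stabilised bicyclic oxocarbenium ion 9 (loss of a proton from 9 to the enol ether is harmless because reprotonation returns 9), and Et3SiH transfers hydride to C2 from the convex face, which places hydrogen exo and the aryl group endo, cis to the C3 branch (4R in 10). The closest known reaction type is the Et3SiH/BF3·OEt2 reduction of cyclic hemiketals to ethers (reductive etherification), familiar from aryl C-glycoside and furofuran chemistry. Two selectivities are needed: the cyclic cation must be reduced and not the open ketone of the trans epimer, which the order of addition (Lewis acid first, silane only after equilibration and cooling) and the far higher electrophilicity of 9 should secure; and the product must not re-ionise at its benzylic ether, which the electron-withdrawing lactone, the low temperature and the cold basic quench should secure. C4 (the lactone α-carbon, R) is a spectator because lactone enolisation is far slower than ketone enolisation under these conditions.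

**Step 4**
Reactants: 10 (3aR,4R,6aR)-4-(3,4-dimethoxyphenyl)tetrahydro-1H,3H-furo[3,4-c]furan-1-one; 11 5-bromo-1,2,3-trimethoxybenzene
Product: 14 [(3R,4R,5R)-5-(3,4-dimethoxyphenyl)-4-(hydroxymethyl)tetrahydrofuran-3-yl](3,4,5-trimethoxyphenyl)methanone (all-cis hydroxy ketone), via aryllithium 12 (not isolated), via lactol 13 (not isolated)
Conditions: 11 (1.25 equiv), n-BuLi (1.2 equiv), THF, −78 °C; then 10, −78 °C; sat. aq. NH4Cl at −78 °C
Reagents that add atoms: none
Why: Bromine–lithium exchange followed by 1,2-addition of an aryllithium to a γ-lactone; the lithium hemiketalate is stable at −78 °C, which should stop the reaction after one addition (the logic of aryllithium additions to sugar lactones) and makes an amide detour and hydroxyl protection unnecessary. Protonation gives lactol 13, the closed tautomer of 14, and the pair is carried on unseparated; no stereocentre is touched.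

**Step 5**
Reactants: 14 [(3R,4R,5R)-5-(3,4-dimethoxyphenyl)-4-(hydroxymethyl)tetrahydrofuran-3-yl](3,4,5-trimethoxyphenyl)methanone
Product: 15 [(3S,4R,5R)-5-(3,4-dimethoxyphenyl)-4-(hydroxymethyl)tetrahydrofuran-3-yl](3,4,5-trimethoxyphenyl)methanone (the target; 2R,3R,4S in target numbering)
Conditions: DBU (1 equiv), CH2Cl2, rt; chromatography on neutralised silica
Reagents that add atoms: none
Why: Base-mediated epimerisation alpha to a ketone through the enolate; the all-cis 14 is strained and its trans epimer cannot close to a lactol, so the equilibrium should drain to 15, with C2 and C3 (target numbering) untouched because neither is acidic. The mild amidine base is chosen to keep expulsion of O1 from C5 (retro-oxa-Michael) in check, and no acid is used after step 3, so the benzylic ether keeps its cis configuration.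

## Compound list

1 | (S)-paraconic acid, (3S)-5-oxotetrahydrofuran-3-carboxylic acid | OC(=O)[C@@H]1COC(=O)C1 | starting material
2 | dilithium salt of 1 (lactone enolate and carboxylate, original centre retained) | [Li+].[Li+].[O-]C(=O)[C@@H]1COC([O-])=C1 | intermediate
3 | (3S,4R)-4-(hydroxymethyl)-5-oxotetrahydrofuran-3-carboxylic acid | OC(=O)[C@@H]1COC(=O)[C@H]1CO | intermediate
4 | veratrole (1,2-dimethoxybenzene) | COc1ccccc1OC | starting material
5 | mixed anhydride of (3S,4R)-5-oxo-4-[(trifluoroacetoxy)methyl]tetrahydrofuran-3-carboxylic acid with trifluoroacetic acid | FC(F)(F)C(=O)OC(=O)[C@@H]1COC(=O)[C@H]1COC(=O)C(F)(F)F | intermediate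
6 | [(3R)-4-(3,4-dimethoxybenzoyl)-2-oxotetrahydrofuran-3-yl]methyl trifluoroacetate, both C4 epimers | COc1ccc(C(=O)C2COC(=O)[C@H]2COC(=O)C(F)(F)F)cc1OC | intermediate
7 | (3R)-4-(3,4-dimethoxybenzoyl)-3-(hydroxymethyl)dihydrofuran-2(3H)-one, both C4 epimers | COc1ccc(C(=O)C2COC(=O)[C@H]2CO)cc1OC | intermediate
8 | (3aR,6aR)-4-(3,4-dimethoxyphenyl)-4-hydroxytetrahydro-1H,3H-furo[3,4-c]furan-1-one (cis-fused hemiketal, both anomers) | COc1ccc(C2(O)OC[C@@H]3C(=O)OC[C@H]23)cc1OC | intermediate
9 | cis-fused bicyclic 2-aryl oxocarbenium ion derived from 8 (3aR,6aR), hydroxytrifluoroborate salt | COc1ccc(C2=[O+]C[C@@H]3C(=O)OC[C@H]23)cc1OC.O[B-](F)(F)F | intermediate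
10 | (3aR,4R,6aR)-4-(3,4-dimethoxyphenyl)tetrahydro-1H,3H-furo[3,4-c]furan-1-one | COc1ccc([C@@H]2OC[C@@H]3C(=O)OC[C@H]23)cc1OC | intermediate
11 | 5-bromo-1,2,3-trimethoxybenzene | COc1cc(Br)cc(OC)c1OC | starting material
12 | (3,4,5-trimethoxyphenyl)lithium | [Li]c1cc(OC)c(OC)c(OC)c1 | intermediate
13 | (3aR,4R,6aR)-4-(3,4-dimethoxyphenyl)-1-(3,4,5-trimethoxyphenyl)tetrahydro-1H,3H-furo[3,4-c]furan-1-ol (lactol, both anomers) | COc1ccc([C@@H]2OC[C@@H]3C(O)(c4cc(OC)c(OC)c(OC)c4)OC[C@H]23)cc1OC | intermediate
14 | [(3R,4R,5R)-5-(3,4-dimethoxyphenyl)-4-(hydroxymethyl)tetrahydrofuran-3-yl](3,4,5-trimethoxyphenyl)methanone | COc1ccc([C@@H]2OC[C@H](C(=O)c3cc(OC)c(OC)c(OC)c3)[C@@H]2CO)cc1OC | intermediate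
15 | [(3S,4R,5R)-5-(3,4-dimethoxyphenyl)-4-(hydroxymethyl)tetrahydrofuran-3-yl](3,4,5-trimethoxyphenyl)methanone | COc1ccc([C@@H]2OC[C@@H](C(=O)c3cc(OC)c(OC)c(OC)c3)[C@@H]2CO)cc1OC | target

## Step count and least certain steps

Total step count: 5. Longest linear sequence: 5 steps (1 → 3 → 7 → 10 → 14 → 15); 4 and 11 enter as purchased reagents.

**Step 3 (key step).** Epimerisation of the ketone α-carbon may be slower than side reactions of the open trans epimer: ionic hydrogenation of the aryl ketone once silane is present, or acid-promoted loss of the lactone carboxylate beta to the enol. Prolonged exposure to BF3 may also re-ionise the benzylic ether, leading to the exo-aryl isomer or to reductive ring opening. The fallback separates equilibration from reduction. Setting out from 7, camphorsulfonic acid and HC(OMe)3 in MeOH at 40 °C would equilibrate the ketone α-carbon under protic conditions and trap the cis epimer as the cyclic methyl ketal F1, which is isolated. Et3SiH and BF3·OEt2 in CH2Cl2 at −78 °C would then reduce it through the same cation and return to the route at 10.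

**Step 1.** Facial selectivity towards so small an electrophile may be poor, and since the cis adduct ends in the enantiomeric series, diastereomeric leakage becomes loss of enantiomeric purity. The very polar product may be lost to water, and the lactone may open at high pH to the meso diacid diol and reclose at random. The fallback changes the one-carbon electrophile. Setting out from 1, the same dianion 2 would be alkylated with benzyl chloromethyl ether to the benzyl ether acid F2, which is lipophilic, arises from a bulkier electrophile, and has two chemically distinct oxygenated arms. Acylation of 4 under the conditions of step 2, through the mixed anhydride F3, would give the keto benzyl ether F4. Hydrogenolysis (H2, Pd/C, EtOAc) would return to the route at 7.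

**Step 2.** Acyl transfer from the hindered secondary mixed anhydride may be incomplete. The hydroxy acid may form ester oligomers before its hydroxyl is capped. Acylative opening of the lactone would pass through a meso species. Trifluoroacetate may be eliminated to an α-methylene lactone during work-up. The fallback is the stepwise acid chloride route. Setting out from 3, Ac2O in pyridine would give the acetate acid F5. (COCl)2 with catalytic DMF would give the acid chloride F6. Acylation of 4 with SnCl4 in CH2Cl2 at 0 °C would give the keto acetate F7. HCl in MeOH at 0 °C → rt would remove the acetate and return to the route at 7; any cyclic methyl ketal formed there reduces to 10 in step 3 as well.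

**Step 5.** The equilibrium may stall at the lactol 13 (ring–chain trapping of the cis series), or the base may open the ring by expulsion of O1 from C5. The fallback removes the hydroxyl from the equilibrium. Setting out from 14, TBSCl and imidazole in DMF would give the cis silyl ether ketone F8, which cannot form a lactol. DBU in CH2Cl2 would give the trans silyl ether ketone F9. Bu4NF buffered with AcOH in THF would remove the silyl group without acid stress on the benzylic ether and return to the route at 15.

## Further compounds

F1 | step 3 | (3aR,6aR)-4-(3,4-dimethoxyphenyl)-4-methoxytetrahydro-1H,3H-furo[3,4-c]furan-1-one | COc1ccc(C2(OC)OC[C@@H]3C(=O)OC[C@H]23)cc1OC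
F2 | step 1 | (3S,4R)-4-[(benzyloxy)methyl]-5-oxotetrahydrofuran-3-carboxylic acid | OC(=O)[C@@H]1COC(=O)[C@H]1COCc1ccccc1
F3 | step 1 | mixed anhydride of F2 with trifluoroacetic acid | FC(F)(F)C(=O)OC(=O)[C@@H]1COC(=O)[C@H]1COCc1ccccc1
F4 | step 1 | (3R)-3-[(benzyloxy)methyl]-4-(3,4-dimethoxybenzoyl)dihydrofuran-2(3H)-one, both C4 epimers | COc1ccc(C(=O)C2COC(=O)[C@H]2COCc2ccccc2)cc1OC
F5 | step 2 | (3S,4R)-4-(acetoxymethyl)-5-oxotetrahydrofuran-3-carboxylic acid | OC(=O)[C@@H]1COC(=O)[C@H]1COC(C)=O
F6 | step 2 | (3S,4R)-4-(acetoxymethyl)-5-oxotetrahydrofuran-3-carbonyl chloride | ClC(=O)[C@@H]1COC(=O)[C@H]1COC(C)=O
F7 | step 2 | [(3R)-4-(3,4-dimethoxybenzoyl)-2-oxotetrahydrofuran-3-yl]methyl acetate, both C4 epimers | COc1ccc(C(=O)C2COC(=O)[C@H]2COC(C)=O)cc1OC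
F8 | step 5 | [(3R,4R,5R)-4-{[(tert-butyldimethylsilyl)oxy]methyl}-5-(3,4-dimethoxyphenyl)tetrahydrofuran-3-yl](3,4,5-trimethoxyphenyl)methanone | COc1ccc([C@@H]2OC[C@H](C(=O)c3cc(OC)c(OC)c(OC)c3)[C@@H]2CO[Si](C)(C)C(C)(C)C)cc1OC
F9 | step 5 | [(3S,4R,5R)-4-{[(tert-butyldimethylsilyl)oxy]methyl}-5-(3,4-dimethoxyphenyl)tetrahydrofuran-3-yl](3,4,5-trimethoxyphenyl)methanone | COc1ccc([C@@H]2OC[C@@H](C(=O)c3cc(OC)c(OC)c(OC)c3)[C@@H]2CO[Si](C)(C)C(C)(C)C)cc1OC
A1 | alternative 1 | dimethyl (2S,3R)-2-(3,4-dimethoxyphenyl)-3-{[(triisopropylsilyl)oxy]methyl}cyclopropane-1,1-dicarboxylate (aryl and silyloxymethyl trans) | COc1ccc([C@@H]2[C@@H](CO[Si](C(C)C)(C(C)C)C(C)C)C2(C(=O)OC)C(=O)OC)cc1OC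
A2 | alternative 1 | dimethyl (4R,5R)-5-(3,4-dimethoxyphenyl)-4-{[(triisopropylsilyl)oxy]methyl}dihydrofuran-3,3(2H)-dicarboxylate (aryl and silyloxymethyl cis) | COc1ccc([C@@H]2OCC(C(=O)OC)(C(=O)OC)[C@@H]2CO[Si](C(C)C)(C(C)C)C(C)C)cc1OC
A3 | alternative 2 | methyl 2-[(3,4-dimethoxyphenyl)(methoxymethoxy)methyl]-4-(3,4,5-trimethoxyphenyl)-4-[(trimethylsilyl)oxy]but-3-enoate (configuration as in the SMILES, enol geometry open) | COc1ccc([C@H](OCOC)[C@@H](C(=O)OC)C=C(O[Si](C)(C)C)c2cc(OC)c(OC)c(OC)c2)cc1OC
A4 | alternative 2 | methyl (2R,3S,4S)-2-(3,4-dimethoxyphenyl)-4-(3,4,5-trimethoxybenzoyl)tetrahydrofuran-3-carboxylate (2,3-cis, 3,4-trans) | COc1ccc([C@@H]2OC[C@@H](C(=O)c3cc(OC)c(OC)c(OC)c3)[C@@H]2C(=O)OC)cc1OC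
A5 | alternative 3 | (5R)-2-(3,4-dimethoxyphenyl)-5-[1-(3,4,5-trimethoxyphenyl)ethenyl]-4,5-dihydro-1,3-dioxepine (acetal carbon either configuration) | COc1ccc(C2OC=C[C@H](C(=C)c3cc(OC)c(OC)c(OC)c3)CO2)cc1OC
A6 | alternative 3 | (2R,3S,4R)-2-(3,4-dimethoxyphenyl)-4-[1-(3,4,5-trimethoxyphenyl)ethenyl]tetrahydrofuran-3-carbaldehyde (2,3-cis, 3,4-trans) | COc1ccc([C@@H]2OC[C@@H](C(=C)c3cc(OC)c(OC)c(OC)c3)[C@@H]2C=O)cc1OC
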